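Daucane numbering is used (C1 quaternary, C4 carbinol, C5 ring-fusion CH, C6 ester carbinol, C9 ketone). The cyclopentane C1–C2–C3–C4–C5 together with exocyclic C6 is a p-menthane ring in disguise: C1-methyl and C4-isopropyl sit para across C5–C6. The route therefore starts from (S)-terpinen-4-ol, whose C4 carbinol stereocentre is kept, and rests on a photochemical Wolff ring contraction of a 2-diazocyclohexanone: C4 shifts from the carbonyl carbon to C5, the six-membered ring becomes the cyclopentane, and the extruded carbonyl carbon becomes the C6 ester. C1 is set beforehand by conjugate addition; metathesis, γ-oxidation, directed reduction and acylation complete the hydroazulenone.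

Key step: step 5

Remark: (S)-(+)-terpinen-4-ol is assumed to be purchased in high enantiomeric purity; its carbinol centre is the only source of chirality in the route.

Step 1
Reactants: 1 (S)-(+)-terpinen-4-ol
Product: 2 triethyl{[(1S)-4-methyl-1-(propan-2-yl)cyclohex-3-en-1-yl]oxy}silane
Conditions: Et3SiOTf, 2,6-lutidine, CH2Cl2, 0 °C
Reagents that add atoms: triethylsilyl trifluoromethanesulfonate, CC[Si](CC)(CC)OS(=O)(=O)C(F)(F)F
Why: Silyl ether protection of a tertiary alcohol with a silyl triflate and a hindered pyridine base should be clean; the bulky, non-chelating ether is needed later to bias the ring conformation, and no stereocentre is touched.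

Step 2
Reactants: 2
Product: 3 (6R)-3-methyl-6-(propan-2-yl)-6-[(triethylsilyl)oxy]cyclohex-2-en-1-one
Conditions: Rh2(cap)4 (dirhodium tetracaprolactamate, 1 mol%), t-BuOOH (70% aq.), K2CO3, CH2Cl2, rt
Reagents that add atoms: tert-butyl hydroperoxide, CC(C)(C)OO
Why: Radical allylic C–H oxidation with tert-butyl hydroperoxide should attack the methylene between the alkene CH and the carbinol carbon, because hydrogen abstraction there gives the allyl radical with a tertiary terminus and oxygenation at its secondary end leads to the conjugated β-methyl enone (the selectivity pattern of 7-oxidation of Δ5-steroids); the silyl ether and the quaternary carbinol centre are untouched.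

Step 3
Reactants: 3, 4 4-bromo-2-methylbut-1-ene
Product: 6 (3S,6R)-3-methyl-3-(3-methylbut-3-en-1-yl)-6-(propan-2-yl)-6-[(triethylsilyl)oxy]cyclohexan-1-one, via trimethylsilyl enol ether 5 (not isolated)
Conditions: 4, Mg, THF, rt; then 3, CuBr·SMe2 (20 mol%), Me3SiCl, THF, −78 → −30 °C; then K2CO3, MeOH, 0 °C
Reagents that add atoms: none
Why: Copper-catalysed, chlorosilane-accelerated conjugate addition of a Grignard reagent to a β,β-disubstituted enone builds quaternary C1; with isopropyl equatorial and the silyloxy group axial on the α′ carbon, stereoelectronically preferred axial attack on the half-chair should place the new chain cis to isopropyl and trans to the silyloxy group.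

Step 4
Reactants: 6
Product: 8 (3S,6R)-2-diazo-3-methyl-3-(3-methylbut-3-en-1-yl)-6-(propan-2-yl)-6-[(triethylsilyl)oxy]cyclohexan-1-one, via 2-trifluoroacetyl ketone 7 (not isolated)
Conditions: LiN(SiMe3)2, THF, −78 °C; CF3CO2CH2CF3; aq. HCl; then MeSO2N3, Et3N, H2O (1 equiv), MeCN, rt
Reagents that add atoms: methanesulfonyl azide, CS(=O)(=O)N=[N+]=[N-]
Why: Detrifluoroacetylative diazo transfer (Regitz-type transfer to an activated 1,3-dicarbonyl) is suited to hindered ketones, and C5 is the only enolisable position because the other α-carbon (C4) is fully substituted, so the diazo group can only enter between the ketone and C1.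

Step 5
Reactants: 8
Product: 11 methyl (1R,2S,5R)-2-methyl-2-(3-methylbut-3-en-1-yl)-5-(propan-2-yl)-5-[(triethylsilyl)oxy]cyclopentane-1-carboxylate, via ketene 9 (not isolated), via C5-epimeric methyl ester 10 (not isolated)
Conditions: hν (medium-pressure Hg lamp, Pyrex filter), MeOH, rt; then NaOMe (0.3 equiv), MeOH, rt
Reagents that add atoms: methanol, CO
Why: Photolysis expels N2 from the s-cis-locked cyclic α-diazo ketone while the C4–C6 bond migrates to the diazo carbon C5 (Wolff rearrangement), giving a cyclopentylidene ketene that methanol captures as the methyl ester. The closest known reaction type is the photochemical Wolff ring contraction of 2-diazocyclohexanones to cyclopentanecarboxylates. The ring C1–C2–C3–C4–C5 is formed by a 1,2-shift that excises C6 from the six-membered ring C1–C5–C6–C4–C3–C2, not by an end-to-end cyclisation, and C4 migrates with retention, so the terpinen-4-ol stereocentre is carried over. The new stereocentre C5 is first set by protonation of the ester enol and is then equilibrated by methoxide to the more stable epimer, with CO2Me trans to isopropyl and cis to the smaller silyloxy oxygen and the C1 methyl. The step needs rearrangement to outrun carbene insertion or cyclopropanation of the pendant alkene, which the concerted photochemical pathway of the conformationally fixed diazo ketone should secure, and only one group can migrate because C4 is the sole carbon on the carbonyl besides C5. The tertiary silyloxy group is a poor leaving group, so β-elimination under catalytic methoxide at room temperature should stay minor.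

Step 6
Reactants: 11
Product: 13 1-{(1R,2S,5R)-2-methyl-2-(3-methylbut-3-en-1-yl)-5-(propan-2-yl)-5-[(triethylsilyl)oxy]cyclopentyl}prop-2-en-1-one, via Weinreb amide 12 (not isolated)
Conditions: MeNH(OMe)·HCl, i-PrMgCl, THF, −20 °C; then CH2=CHMgBr, 0 °C → rt; poured into cold aq. HCl
Reagents that add atoms: vinylmagnesium bromide, C=C[Mg]Br
Why: The magnesium amide converts the ester in situ into the N-methoxy-N-methylamide, and Grignard addition to this Weinreb amide stops at the chelated adduct and gives the vinyl ketone on acidic quench; C5 is already in its thermodynamic configuration and the silyl ether and 1,1-disubstituted alkene are inert.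

Step 7
Reactants: 13
Product: 14 (3R,3aR,8aS)-6,8a-dimethyl-3-(propan-2-yl)-3-[(triethylsilyl)oxy]-2,3,3a,7,8,8a-hexahydroazulen-4(1H)-one (trans-fused)
Conditions: second-generation Grubbs catalyst [RuCl2(=CHPh)(PCy3)(1,3-dimesitylimidazolidin-2-ylidene)] (5 mol%), toluene (2 mM), 80 °C
Reagents that add atoms: none
Why: Ring-closing metathesis between the vinyl ketone and the 1,1-disubstituted alkene should close the seven-membered ring as a trisubstituted cycloheptenone with loss of ethene; the trans disposition of the two tethers on the cyclopentane gives the trans-fused hydroazulene without touching a stereocentre.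

Step 8
Reactants: 14
Product: 15 (3R,3aR,8aR)-6,8a-dimethyl-3-(propan-2-yl)-3-[(triethylsilyl)oxy]-1,2,3,3a,8,8a-hexahydroazulene-4,7-dione
Conditions: Rh2(cap)4 (dirhodium tetracaprolactamate, 1 mol%), t-BuOOH (70% aq.), 1,2-dichloroethane, 40 °C
Reagents that add atoms: tert-butyl hydroperoxide, CC(C)(C)OO
Why: Allylic (γ) C–H oxidation of an α,β-unsaturated ketone to the 2-ene-1,4-dione should occur at C9, the only allylic ring methylene of the C7=C8 double bond, and thereby installs the C9 ketone of the target; base-free conditions avoid epimerisation at C5.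

Step 9
Reactants: 15
Product: 16 (3R,3aR,8aR)-3-hydroxy-6,8a-dimethyl-3-(propan-2-yl)-1,2,3,3a,8,8a-hexahydroazulene-4,7-dione
Conditions: HF·pyridine, THF, 0 °C → rt
Reagents that add atoms: none
Why: Fluoride-mediated silyl ether cleavage under acidic, non-basic conditions should free the tertiary C4 hydroxyl without retro-aldol cleavage of the β-hydroxy ketone or epimerisation at C5.

Step 10
Reactants: 16
Product: 17 (3R,3aS,4S,8aR)-3,4-dihydroxy-6,8a-dimethyl-3-(propan-2-yl)-2,3,3a,4,8,8a-hexahydroazulen-7(1H)-one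
Conditions: Me4NBH(OAc)3, MeCN/AcOH (1:1), −30 → 0 °C
Reagents that add atoms: none
Why: Hydroxyl-directed triacetoxyborohydride reduction (Evans–Saksena type): the C4 alkoxyborohydride should deliver hydride intramolecularly only to the β-placed C6 carbonyl, on its face syn to the C4 oxygen, giving the anti-1,3-diol with 6S configuration and leaving the C9 enone carbonyl untouched.

Step 11
Reactants: 17, 18 (E)-3-(4-acetoxyphenyl)prop-2-enoic acid
Product: 19 (3R,3aS,4S,8aR)-3-hydroxy-6,8a-dimethyl-7-oxo-3-(propan-2-yl)-1,2,3,3a,4,7,8,8a-octahydroazulen-4-yl (E)-3-(4-acetoxyphenyl)prop-2-enoate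
Conditions: 18, DCC, DMAP (10 mol%), CH2Cl2, 0 °C → rt
Reagents that add atoms: none
Why: Steglich esterification acylates the secondary allylic C6 hydroxyl while the hindered tertiary C4 hydroxyl stays free; C6 keeps its configuration because its C–O bond is not broken.

Step 12
Reactants: 19
Product: 20 (3R,3aS,4S,8aR)-3-hydroxy-6,8a-dimethyl-7-oxo-3-(propan-2-yl)-1,2,3,3a,4,7,8,8a-octahydroazulen-4-yl (E)-3-(4-hydroxyphenyl)prop-2-enoate (CNP0310968.1)
Conditions: K2CO3 (0.5 equiv), MeOH, 0 °C, short reaction time; AcOH quench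
Reagents that add atoms: none
Why: Base-catalysed transesterification with methanol should cleave the aryl acetate far faster than the hindered alkyl cinnamate, releasing the phenol of the target with the enone and all stereocentres intact.

Compound list
1 | (S)-(+)-terpinen-4-ol, (1S)-4-methyl-1-(propan-2-yl)cyclohex-3-en-1-ol | CC1=CC[C@](O)(C(C)C)CC1 | starting material
2 | triethyl{[(1S)-4-methyl-1-(propan-2-yl)cyclohex-3-en-1-yl]oxy}silane | CC1=CC[C@](O[Si](CC)(CC)CC)(C(C)C)CC1 | intermediate
3 | (6R)-3-methyl-6-(propan-2-yl)-6-[(triethylsilyl)oxy]cyclohex-2-en-1-one | CC1=CC(=O)[C@](O[Si](CC)(CC)CC)(C(C)C)CC1 | intermediate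
4 | 4-bromo-2-methylbut-1-ene | C=C(C)CCBr | starting material
5 | trimethyl{[(3S,6R)-3-methyl-3-(3-methylbut-3-en-1-yl)-6-(propan-2-yl)-6-[(triethylsilyl)oxy]cyclohex-1-en-1-yl]oxy}silane | C[C@@]1(CCC(C)=C)C=C(O[Si](C)(C)C)[C@](O[Si](CC)(CC)CC)(C(C)C)CC1 | intermediate (not isolated)
6 | (3S,6R)-3-methyl-3-(3-methylbut-3-en-1-yl)-6-(propan-2-yl)-6-[(triethylsilyl)oxy]cyclohexan-1-one (new chain cis to isopropyl) | C[C@@]1(CCC(C)=C)CC(=O)[C@](O[Si](CC)(CC)CC)(C(C)C)CC1 | intermediate
7 | (3S,6R)-3-methyl-3-(3-methylbut-3-en-1-yl)-6-(propan-2-yl)-6-[(triethylsilyl)oxy]-2-(trifluoroacetyl)cyclohexan-1-one (C2 unassigned, enolised) | C[C@@]1(CCC(C)=C)C(C(=O)C(F)(F)F)C(=O)[C@](O[Si](CC)(CC)CC)(C(C)C)CC1 | intermediate (not isolated)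
8 | (3S,6R)-2-diazo-3-methyl-3-(3-methylbut-3-en-1-yl)-6-(propan-2-yl)-6-[(triethylsilyl)oxy]cyclohexan-1-one | C[C@@]1(CCC(C)=C)C(=[N+]=[N-])C(=O)[C@](O[Si](CC)(CC)CC)(C(C)C)CC1 | intermediate
9 | {(2S,5R)-2-methyl-2-(3-methylbut-3-en-1-yl)-5-(propan-2-yl)-5-[(triethylsilyl)oxy]cyclopentylidene}methanone (ketene) | C[C@@]1(CCC(C)=C)C(=C=O)[C@](O[Si](CC)(CC)CC)(C(C)C)CC1 | intermediate (not isolated)
10 | methyl (1S,2S,5R)-2-methyl-2-(3-methylbut-3-en-1-yl)-5-(propan-2-yl)-5-[(triethylsilyl)oxy]cyclopentane-1-carboxylate (ester cis to isopropyl) | C[C@@]1(CCC(C)=C)[C@H](C(=O)OC)[C@](O[Si](CC)(CC)CC)(C(C)C)CC1 | intermediate (not isolated)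
11 | methyl (1R,2S,5R)-2-methyl-2-(3-methylbut-3-en-1-yl)-5-(propan-2-yl)-5-[(triethylsilyl)oxy]cyclopentane-1-carboxylate (ester cis to the silyloxy group and the ring methyl) | C[C@@]1(CCC(C)=C)[C@@H](C(=O)OC)[C@](O[Si](CC)(CC)CC)(C(C)C)CC1 | intermediate
12 | (1R,2S,5R)-N-methoxy-N,2-dimethyl-2-(3-methylbut-3-en-1-yl)-5-(propan-2-yl)-5-[(triethylsilyl)oxy]cyclopentane-1-carboxamide | C[C@@]1(CCC(C)=C)[C@@H](C(=O)N(C)OC)[C@](O[Si](CC)(CC)CC)(C(C)C)CC1 | intermediate (not isolated)
13 | 1-{(1R,2S,5R)-2-methyl-2-(3-methylbut-3-en-1-yl)-5-(propan-2-yl)-5-[(triethylsilyl)oxy]cyclopentyl}prop-2-en-1-one | C[C@@]1(CCC(C)=C)[C@@H](C(=O)C=C)[C@](O[Si](CC)(CC)CC)(C(C)C)CC1 | intermediate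
14 | (3R,3aR,8aS)-6,8a-dimethyl-3-(propan-2-yl)-3-[(triethylsilyl)oxy]-2,3,3a,7,8,8a-hexahydroazulen-4(1H)-one (trans-fused) | C[C@@]12CCC(C)=CC(=O)[C@H]1[C@](O[Si](CC)(CC)CC)(C(C)C)CC2 | intermediate
15 | (3R,3aR,8aR)-6,8a-dimethyl-3-(propan-2-yl)-3-[(triethylsilyl)oxy]-1,2,3,3a,8,8a-hexahydroazulene-4,7-dione | C[C@@]12CC(=O)C(C)=CC(=O)[C@H]1[C@](O[Si](CC)(CC)CC)(C(C)C)CC2 | intermediate
16 | (3R,3aR,8aR)-3-hydroxy-6,8a-dimethyl-3-(propan-2-yl)-1,2,3,3a,8,8a-hexahydroazulene-4,7-dione | C[C@@]12CC(=O)C(C)=CC(=O)[C@H]1[C@](O)(C(C)C)CC2 | intermediate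
17 | (3R,3aS,4S,8aR)-3,4-dihydroxy-6,8a-dimethyl-3-(propan-2-yl)-2,3,3a,4,8,8a-hexahydroazulen-7(1H)-one (4β,6α-dihydroxydauc-7-en-9-one) | C[C@@]12CC(=O)C(C)=C[C@H](O)[C@H]1[C@](O)(C(C)C)CC2 | intermediate
18 | (E)-3-(4-acetoxyphenyl)prop-2-enoic acid (4-acetoxycinnamic acid) | CC(=O)Oc1ccc(/C=C/C(=O)O)cc1 | starting material
19 | (3R,3aS,4S,8aR)-3-hydroxy-6,8a-dimethyl-7-oxo-3-(propan-2-yl)-1,2,3,3a,4,7,8,8a-octahydroazulen-4-yl (E)-3-(4-acetoxyphenyl)prop-2-enoate | C[C@@]12CC(=O)C(C)=C[C@H](OC(=O)/C=C/c3ccc(OC(C)=O)cc3)[C@H]1[C@](O)(C(C)C)CC2 | intermediate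
20 | (3R,3aS,4S,8aR)-3-hydroxy-6,8a-dimethyl-7-oxo-3-(propan-2-yl)-1,2,3,3a,4,7,8,8a-octahydroazulen-4-yl (E)-3-(4-hydroxyphenyl)prop-2-enoate; daucane descriptors 1R,4R,5S,6S | C[C@@]12CC(=O)C(C)=C[C@H](OC(=O)/C=C/c3ccc(O)cc3)[C@H]1[C@](O)(C(C)C)CC2 | target

Total step count: 12. Longest linear sequence: 12 steps (1 → 20); 4 and 18 are purchased.

Steps most likely to fail

Step 2: the allylic oxidation may lack regiocontrol, with attack at the other ring methylene or at the allylic methyl instead of the hindered methylene next to the carbinol carbon. The fallback sets out from 2. Epoxidation with mCPBA (NaHCO3, CH2Cl2) should give 4-methyl-1-(propan-2-yl)-1-[(triethylsilyl)oxy]-1,2-epoxide of 2, the 7-oxabicyclo[4.1.0]heptane F1 (either epoxide face). Opening with PhSeNa, made from (PhSe)2 and NaBH4 in EtOH, at the secondary epoxide carbon should give the trans β-hydroxy selenide F2. Oxidation with H2O2 and selenoxide syn-elimination, possible only toward the required methylene, should give the tertiary allylic alcohol F3. Oxidative 1,3-transposition with pyridinium chlorochromate (C5H5NH)[CrO3Cl] in CH2Cl2 returns to the route at 3.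

Step 8: the late C–H oxidation may lack chemoselectivity, with attack at the allylic methyl or the tertiary C5–H, or over-oxidation. The fallback sets out from 14. Me3SiOTf and Et3N should give the extended silyl dienol ether F4. Its γ-oxidation with mCPBA, the reaction type used for 6-hydroxylation of steroidal dienol ethers, should give the 9-hydroxy enone F5 as a mixture of C9 epimers. Oxidation with Dess–Martin periodinane returns to the route at 15.

Step 10: facial selectivity may be poor, or boron exchange at the hindered tertiary alcohol may be slow, so that the wrong C6 epimer forms. The fallback sets out from 16. The complementary chelation-controlled reduction (Et2BOMe, NaBH4, THF/MeOH, −78 °C; external hydride onto the boron chelate, Narasaka–Prasad type) should give the syn-diol, the 6-epimeric diol F6. Mitsunobu esterification of F6 with 18 (PPh3, diisopropyl azodicarboxylate, toluene) sets C6 by inversion and returns to the route at 19.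

Further compounds
F1 | step 2 | triethyl{[1-methyl-4-(propan-2-yl)-7-oxabicyclo[4.1.0]heptan-4-yl]oxy}silane (carbinol centre as in 2, either epoxide face) | CC12OC1C[C@](O[Si](CC)(CC)CC)(C(C)C)CC2
F2 | step 2 | 1-methyl-2-(phenylselanyl)-4-(propan-2-yl)-4-[(triethylsilyl)oxy]cyclohexan-1-ol (carbinol centre as in 2, hydroxyl and selenide trans) | CC1(O)C([Se]c2ccccc2)C[C@](O[Si](CC)(CC)CC)(C(C)C)CC1
F3 | step 2 | 1-methyl-4-(propan-2-yl)-4-[(triethylsilyl)oxy]cyclohex-2-en-1-ol (silyloxy-bearing centre as in 2) | CC1(O)C=C[C@](O[Si](CC)(CC)CC)(C(C)C)CC1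
F4 | step 8 | {[6,8a-dimethyl-3-(propan-2-yl)-3-[(triethylsilyl)oxy]-1,2,3,3a,8,8a-hexahydroazulen-4-yl]oxy}trimethylsilane (stereocentres as in 14) | C[C@@]12CC=C(C)C=C(O[Si](C)(C)C)[C@H]1[C@](O[Si](CC)(CC)CC)(C(C)C)CC2
F5 | step 8 | 7-hydroxy-6,8a-dimethyl-3-(propan-2-yl)-3-[(triethylsilyl)oxy]-2,3,3a,7,8,8a-hexahydroazulen-4(1H)-one (other stereocentres as in 14, carbinol epimers) | C[C@@]12CC(O)C(C)=CC(=O)[C@H]1[C@](O[Si](CC)(CC)CC)(C(C)C)CC2
F6 | step 10 | (3R,3aS,4R,8aR)-3,4-dihydroxy-6,8a-dimethyl-3-(propan-2-yl)-2,3,3a,4,8,8a-hexahydroazulen-7(1H)-one (6-epimer of 17) | C[C@@]12CC(=O)C(C)=C[C@@H](O)[C@H]1[C@](O)(C(C)C)CC2
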